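**Assumption:** the target SMILES has no stereocentres or stereodefined double bonds, so the molecule is treated as achiral and no asymmetric step is needed.

## Retrosynthetic overview

1. The quinone is unmasked last, by mild oxidation of the ring-A hydroquinone obtained on global O-demethylation of a tri-O-methyl macrocycle.
2. The 18-membered macrocycle is the only ring formed; it is closed at the ring A–ring B two-carbon bridge by McMurry coupling of an acyclic dialdehyde, followed by alkene hydrogenation.
3. The dialdehyde comes from a Heck union (then C=C reduction) of two diaryl-ether halves of similar size: the A–O–D styrene 8 and the B–O–C aryl bromide 15.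
4. Fragment 8 comes from Ullmann etherification of 2-bromo-3,6-dimethoxybenzaldehyde (from hydroquinone) with 3-vinylphenol. Fragment 15 comes from SNAr of 5-bromo-2-methoxyphenol (from 4-bromophenol) with 4-fluorobenzaldehyde.
5. Ring order: all four benzene rings are purchased; the macrocycle forms at step 13; the quinone is generated at step 16.

## Route

### Fragment A–O–D (steps 1–5)

**Step 1**
Reactants: 1, hydroquinone
Product: 2, 1,4-dimethoxybenzene
Conditions: Me2SO4, K2CO3, acetone, reflux
Reagents that add atoms: dimethyl sulfate, COS(=O)(=O)OC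
Why: Williamson O-methylation of both phenols masks the future quinone as a robust dimethyl ether.

**Step 2**
Reactants: 2, 1,4-dimethoxybenzene
Product: 3, 2-bromo-1,4-dimethoxybenzene
Conditions: NBS (1.05 equiv), MeCN, rt
Reagents that add atoms: N-bromosuccinimide, BrN1C(=O)CCC1=O
Why: Electrophilic aromatic bromination of the activated ring stops cleanly at the monobromide.

**Step 3**
Reactants: 3, 2-bromo-1,4-dimethoxybenzene
Product: 4, 2-bromo-3,6-dimethoxybenzaldehyde
Conditions: LDA, THF, −78 °C; then DMF; aq. NH4Cl
Reagents that add atoms: N,N-dimethylformamide, CN(C)C=O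
Why: Directed ortho-metalation with a non-nucleophilic amide base removes the proton flanked by Br and OMe without Br/Li exchange, and DMF formylates that position.

**Step 4**
Reactants: 5, 3-iodophenol; 6, potassium vinyltrifluoroborate
Product: 7, 3-vinylphenol (3-ethenylphenol)
Conditions: PdCl2(dppf) (2 mol %), Et3N, n-PrOH, 85 °C
Reagents that add atoms: none
Why: Suzuki–Miyaura vinylation of the aryl iodide tolerates the free phenol and installs the two bridge carbons.

**Step 5**
Reactants: 4, 2-bromo-3,6-dimethoxybenzaldehyde; 7, 3-vinylphenol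
Product: 8, 2-(3-ethenylphenoxy)-3,6-dimethoxybenzaldehyde
Conditions: CuI (10 mol %), picolinic acid (20 mol %), K3PO4, DMSO, 90 °C (trace BHT)
Reagents that add atoms: none
Why: Ligand-accelerated Ullmann diaryl-ether synthesis; the ortho-formyl group activates the only C–halogen bond present, so there is no chemoselectivity issue.

### Fragment B–O–C (steps 6–10)

**Step 6**
Reactants: 9, 4-bromophenol
Product: 10, 5-bromo-2-hydroxybenzaldehyde
Conditions: MgCl2, Et3N, (CH2O)n, MeCN, reflux
Reagents that add atoms: paraformaldehyde (formaldehyde), C=O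
Why: Magnesium-phenoxide-mediated ortho-formylation (Casnati–Skattebøl) is ortho-specific, fixing the second oxygen position next to the phenol and meta to Br.

**Step 7**
Reactants: 10, 5-bromo-2-hydroxybenzaldehyde
Product: 11, 5-bromo-2-methoxybenzaldehyde
Conditions: MeI, K2CO3, DMF, rt
Reagents that add atoms: iodomethane, CI
Why: Williamson methylation protects the oxygen that ends up as the free ring-C phenol (para to the bridge).

**Step 8**
Reactants: 11, 5-bromo-2-methoxybenzaldehyde
Product: 12, 5-bromo-2-methoxyphenol
Conditions: mCPBA, CH2Cl2, rt; then K2CO3, MeOH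
Reagents that add atoms: mCPBA, OOC(=O)c1cccc(Cl)c1
Why: Baeyer–Villiger/Dakin oxidation; the electron-rich o-methoxyaryl group migrates to give the aryl formate, which is methanolysed to the phenol.

**Step 9**
Reactants: 13, 1-bromo-4-fluorobenzene
Product: 14, 4-fluorobenzaldehyde
Conditions: Mg, THF; then DMF, 0 °C; aq. HCl
Reagents that add atoms: N,N-dimethylformamide, CN(C)C=O
Why: Grignard formation occurs only at C–Br, and Bouveault formylation with DMF gives the SNAr-activated fluoroaldehyde.

**Step 10**
Reactants: 12, 5-bromo-2-methoxyphenol; 14, 4-fluorobenzaldehyde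
Product: 15, 4-(5-bromo-2-methoxyphenoxy)benzaldehyde
Conditions: K2CO3, DMF, 120 °C
Reagents that add atoms: none
Why: SNAr of the phenoxide on the para-formyl-activated aryl fluoride; the unactivated aryl bromide is inert without metal.

### Fragment union and endgame (steps 11–16)

**Step 11**
Reactants: 8, 2-(3-ethenylphenoxy)-3,6-dimethoxybenzaldehyde; 15, 4-(5-bromo-2-methoxyphenoxy)benzaldehyde
Product: 16, 2-{3-[(E)-2-[3-(4-formylphenoxy)-4-methoxyphenyl]ethenyl]phenoxy}-3,6-dimethoxybenzaldehyde
Conditions: Pd(OAc)2 (5 mol %), P(o-tol)3 (10 mol %), Et3N, DMF, 100 °C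
Reagents that add atoms: none
Why: Mizoroki–Heck arylation of the styrene at its terminal carbon joins the two halves as the E-stilbene and leaves both aldehydes untouched.

**Step 12**
Reactants: 16, (E)-stilbene dialdehyde
Product: 17, 2-{3-[2-[3-(4-formylphenoxy)-4-methoxyphenyl]ethyl]phenoxy}-3,6-dimethoxybenzaldehyde
Conditions: H2 (1 atm), 10% Pd/C, Ph2S (cat.), EtOAc, rt
Reagents that add atoms: none
Why: Sulfide-poisoned Pd/C hydrogenates the C=C bond chemoselectively without reducing aromatic aldehydes, giving the flexible bibenzyl needed for ring closure.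

**Step 13**
Reactants: 17, bibenzyl dialdehyde
Product: 18, macrocyclic stilbene with a CH=CH bridge between ring A and ring B (tri-O-methyl; Z drawn, any E isomer is carried forward)
Conditions: TiCl4, Zn, pyridine, THF, reflux; 17 added by syringe pump over 24 h (final ca. 1 mM)
Reagents that add atoms: none
Why: Intramolecular McMurry reductive carbonyl coupling under high dilution closes the 18-membered ring; the alkene geometry is irrelevant because it is reduced next.

**Step 14**
Reactants: 18, macrocyclic stilbene
Product: 19, saturated macrocycle (marchantinquinone hydroquinone trimethyl ether)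
Conditions: H2 (1 atm), 10% Pd/C, EtOAc/MeOH, rt
Reagents that add atoms: none
Why: Catalytic hydrogenation of the stilbene gives the second CH2CH2 bridge; aryl and methyl ethers are inert.

**Step 15**
Reactants: 19, saturated trimethyl ether
Product: 20, ring-A hydroquinone/ring-C phenol macrocycle (marchantinquinone hydroquinone)
Conditions: BBr3 (8 equiv), CH2Cl2, −78 °C to rt; aqueous work-up under Ar
Reagents that add atoms: none
Why: Lewis-acid cleavage of the three aryl methyl ethers; the diaryl ethers are not cleaved by BBr3.

**Step 16**
Reactants: 20, hydroquinone–phenol macrocycle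
Product: 21, marchantinquinone
Conditions: Ag2O (2.5 equiv), MgSO4, Et2O/THF, rt, dark
Reagents that add atoms: none
Why: Mild two-electron oxidation converts only the p-hydroquinone to the p-benzoquinone; the isolated ring-C monophenol has a much higher oxidation potential and is untouched.

## Compound list

1 | hydroquinone | Oc1ccc(O)cc1 | starting material
2 | 1,4-dimethoxybenzene | COc1ccc(OC)cc1 | intermediate
3 | 2-bromo-1,4-dimethoxybenzene | COc1ccc(OC)c(Br)c1 | intermediate
4 | 2-bromo-3,6-dimethoxybenzaldehyde | COc1ccc(OC)c(C=O)c1Br | intermediate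
5 | 3-iodophenol | Oc1cccc(I)c1 | starting material
6 | potassium vinyltrifluoroborate | [K+].C=C[B-](F)(F)F | starting material
7 | 3-vinylphenol | Oc1cccc(C=C)c1 | intermediate
8 | 2-(3-ethenylphenoxy)-3,6-dimethoxybenzaldehyde | COc1ccc(OC)c(C=O)c1Oc1cccc(C=C)c1 | intermediate
9 | 4-bromophenol | Oc1ccc(Br)cc1 | starting material
10 | 5-bromo-2-hydroxybenzaldehyde | O=Cc1cc(Br)ccc1O | intermediate
11 | 5-bromo-2-methoxybenzaldehyde | COc1ccc(Br)cc1C=O | intermediate
12 | 5-bromo-2-methoxyphenol | COc1ccc(Br)cc1O | intermediate
13 | 1-bromo-4-fluorobenzene | Fc1ccc(Br)cc1 | starting material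
14 | 4-fluorobenzaldehyde | O=Cc1ccc(F)cc1 | intermediate
15 | 4-(5-bromo-2-methoxyphenoxy)benzaldehyde | COc1ccc(Br)cc1Oc1ccc(C=O)cc1 | intermediate
16 | 2-{3-[(E)-2-[3-(4-formylphenoxy)-4-methoxyphenyl]ethenyl]phenoxy}-3,6-dimethoxybenzaldehyde | COc1ccc(OC)c(C=O)c1Oc1cccc(c1)/C=C/c1ccc(OC)c(c1)Oc1ccc(C=O)cc1 | intermediate
17 | 2-{3-[2-[3-(4-formylphenoxy)-4-methoxyphenyl]ethyl]phenoxy}-3,6-dimethoxybenzaldehyde | COc1ccc(OC)c(C=O)c1Oc1cccc(c1)CCc1ccc(OC)c(c1)Oc1ccc(C=O)cc1 | intermediate
18 | macrocyclic (Z)-stilbene, tri-O-methyl (ring A–CH=CH–ring B) | COc1ccc(OC)c2c1/C=C\c1ccc(cc1)Oc1cc(ccc1OC)CCc1cccc(c1)O2 | intermediate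
19 | marchantinquinone hydroquinone trimethyl ether | COc1ccc(OC)c2c1CCc1ccc(cc1)Oc1cc(ccc1OC)CCc1cccc(c1)O2 | intermediate
20 | marchantinquinone hydroquinone (triol) | Oc1ccc(O)c2c1CCc1ccc(cc1)Oc1cc(ccc1O)CCc1cccc(c1)O2 | intermediate
21 | marchantinquinone | O=C1C=CC(=O)C2=C1CCc1ccc(cc1)Oc1cc(ccc1O)CCc1cccc(c1)O2 | target

## Summary

**Total steps:** 16
**Longest linear sequence:** 10 (steps 1, 2, 3, 5, 11–16; the 4-bromophenol branch, steps 6, 7, 8, 10, 11–16, is also 10)

**Three steps most likely to fail, with fallbacks**

1. **Step 13, McMurry macrocyclisation.** The ring-A aldehyde is doubly ortho-substituted and the ring is strained, so pinacol and oligomer by-products are likely. Fallback: close the same bridge by intramolecular Wittig instead. Carry the ring-B carbon at the ester oxidation level and the ring-A aldehyde as a dioxolane; after the bridge hydrogenation convert ester → CH2OH → CH2PPh3Br, unmask the aldehyde, and cyclise with NaOMe in CH2Cl2 under high dilution, then hydrogenate.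

2. **Step 5, Ullmann etherification.** The aryl bromide is electron-rich and flanked on both sides, and the styrene must survive 90 °C. Fallback: a metal-free SNAr route. Make 2-fluoro-3,6-dimethoxybenzaldehyde from 2 (n-BuLi/TMEDA then NFSI; n-BuLi then DMF) and displace the ortho-formyl-activated fluoride with phenol 7 (K2CO3, DMF, 120–140 °C).

3. **Step 11, Heck union.** The electron-rich aryl bromide is sluggish, and some 1,1-diarylethene regioisomer or styrene oligomer may form. Fallback: an sp3–sp2 B-alkyl Suzuki coupling. Protect the aldehydes of 8 and 15 as dioxolanes, hydroborate the styrene with 9-BBN, couple with the aryl bromide (PdCl2(dppf), K3PO4, THF/H2O), and hydrolyse the acetals on acidic work-up. This gives 17 directly and also removes the need for step 12.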